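## Retrosynthetic overview

1. The last bond is C19–C20, made by Stille coupling of a C1–C19 lactone vinyl iodide with a C20–C28 2‑stannyl allylic alcohol; no protecting groups are carried.
2. The δ‑lactone (the only ring) is closed one step earlier by 1,3‑anti reduction and lactonisation of a δ‑hydroxy‑β‑keto ester. Its C4–C5 bond and C5 centre come from a new silylium‑IDPi vinylogous Mukaiyama aldol with Chan's diene.
3. The C5–C17 skipped polyol is grown from (E)‑3‑iodo‑2‑methylacrolein by three chiral‑phosphoric‑acid crotyl‑/allylborations (C16/C17, then C13, then C9), each followed by cross‑metathesis with crotonaldehyde.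
4. C20–C28 comes from 1‑butene by three Zr‑catalysed asymmetric carboaluminations (C26, C24, C22), alkyne homologation with formaldehyde and syn‑hydrostannation.

Assumption: the SMILES is taken as drawn (3R,5R,9R,13R,16S,17R,22R,24S,26S; 6E,10E,14E,18E,20Z), and every locant "Cn" below counts the main chain from the lactone carbonyl (C1) to the ethyl terminus (C28).

## Route

Step 1
Reactants: 1 prop-2-yn-1-ol
Product: 3 (2E)-3-iodo-2-methylprop-2-en-1-ol, via vinylalane 2 (not isolated)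
Conditions: Me3Al (3 equiv), Cp2ZrCl2 (0.25 equiv), CH2Cl2, 0 °C to rt; then I2, THF, −30 to 0 °C
Reagents that add atoms: trimethylaluminium C[Al](C)C; iodine II
Why: Zr‑catalysed Negishi carboalumination adds methyl and aluminium syn across the alkyne with aluminium at the terminus, and iodinolysis with retention gives the (E)‑iodide.

Step 2
Reactants: 3 (2E)-3-iodo-2-methylprop-2-en-1-ol
Product: 4 (2E)-3-iodo-2-methylprop-2-enal
Conditions: MnO2 (15 equiv), CH2Cl2, rt; filtered and used as a solution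
Reagents that add atoms: none
Why: Allylic oxidation with MnO2 stops at the enal and leaves the vinyl iodide and its geometry untouched.

Step 3
Reactants: 4 (2E)-3-iodo-2-methylprop-2-enal; 5 (Z)-crotylboronic acid pinacol ester
Product: 6 (1E,3R,4S)-1-iodo-2,4-dimethylhexa-1,5-dien-3-ol
Conditions: (R)-TRIP [(R)-3,3′-bis(2,4,6-triisopropylphenyl)-BINOL hydrogen phosphate] (5 mol %), toluene, 4 Å MS, −30 °C; aq NaHCO3
Reagents that add atoms: none
Why: Chiral‑phosphoric‑acid‑catalysed crotylboration through a closed chair transition state, in which (R)-TRIP directs Re‑face attack on the enal (17R) and the (Z)‑crotyl geometry gives the syn methyl (16S).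

Step 4
Reactants: 6 (1E,3R,4S)-1-iodo-2,4-dimethylhexa-1,5-dien-3-ol; 7 (2E)-but-2-enal
Product: 8 (2E,4S,5R,6E)-5-hydroxy-7-iodo-4,6-dimethylhepta-2,6-dienal
Conditions: second-generation Hoveyda–Grubbs catalyst (5 mol %), 7 (5 equiv), CH2Cl2, 40 °C
Reagents that add atoms: none
Why: Cross‑metathesis of the terminal olefin with excess crotonaldehyde gives the (E)‑enal under thermodynamic control, the trisubstituted vinyl iodide being too hindered to react.

Step 5
Reactants: 8 (2E,4S,5R,6E)-5-hydroxy-7-iodo-4,6-dimethylhepta-2,6-dienal; 9 allylboronic acid pinacol ester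
Product: 10 (1E,3R,4S,5E,7R)-1-iodo-2,4-dimethyldeca-1,5,9-triene-3,7-diol
Conditions: (R)-TRIP (5 mol %), 9 (1.5 equiv), toluene, −30 °C; aq NaHCO3
Reagents that add atoms: none
Why: Chiral‑phosphoric‑acid‑catalysed allylboration, catalyst‑controlled Re‑face attack on the enal setting 13R independently of the remote centres and tolerating the free hydroxyl.

Step 6
Reactants: 10 (1E,3R,4S,5E,7R)-1-iodo-2,4-dimethyldeca-1,5,9-triene-3,7-diol; 7 (2E)-but-2-enal
Product: 11 (2E,5R,6E,8S,9R,10E)-5,9-dihydroxy-11-iodo-8,10-dimethylundeca-2,6,10-trienal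
Conditions: second-generation Hoveyda–Grubbs catalyst (5 mol %), 7 (5 equiv), CH2Cl2, 40 °C
Reagents that add atoms: none
Why: Cross‑metathesis is selective for the terminal olefin because the internal C14=C15 olefin is flanked by a branched carbon and a carbinol.

Step 7
Reactants: 11 (2E,5R,6E,8S,9R,10E)-5,9-dihydroxy-11-iodo-8,10-dimethylundeca-2,6,10-trienal; 9 allylboronic acid pinacol ester
Product: 12 (1E,3R,4S,5E,7R,9E,11R)-1-iodo-2,4-dimethyltetradeca-1,5,9,13-tetraene-3,7,11-triol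
Conditions: (R)-TRIP (5 mol %), 9 (1.5 equiv), toluene, −30 °C; aq NaHCO3
Reagents that add atoms: none
Why: Second chiral‑phosphoric‑acid‑catalysed allylboration, again Re‑face attack on the enal, setting 9R.

Step 8
Reactants: 12 (1E,3R,4S,5E,7R,9E,11R)-1-iodo-2,4-dimethyltetradeca-1,5,9,13-tetraene-3,7,11-triol; 7 (2E)-but-2-enal
Product: 13 (2E,5R,6E,9R,10E,12S,13R,14E)-5,9,13-trihydroxy-15-iodo-12,14-dimethylpentadeca-2,6,10,14-tetraenal
Conditions: second-generation Hoveyda–Grubbs catalyst (5 mol %), 7 (5 equiv), CH2Cl2, rt to 40 °C, stopped when 12 is consumed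
Reagents that add atoms: none
Why: Cross‑metathesis of the terminal olefin, which reacts much faster than the internal allylic‑alcohol olefins, gives the (E)‑enal.

Step 9
Reactants: 13 (2E,5R,6E,9R,10E,12S,13R,14E)-5,9,13-trihydroxy-15-iodo-12,14-dimethylpentadeca-2,6,10,14-tetraenal; 14 1-methoxy-1,3-bis(trimethylsilyloxy)buta-1,3-diene (Chan's diene)
Product: 17 methyl (5R,6E,9R,10E,13R,14E,16S,17R,18E)-5,9,13,17-tetrahydroxy-19-iodo-16,18-dimethyl-3-oxononadeca-6,10,14,18-tetraenoate, via tris-TMS ether 15 (not isolated), via persilylated aldol adduct 16 (not isolated)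
Conditions: methallyl-SiMe3 (3.3 equiv), chiral IDPi Brønsted acid (BINOL-derived imidodiphosphorimidate, N-triflyl core, 2 mol %), toluene, −20 °C (isobutene lost); then 14 (1.5 equiv), −78 °C; then citric acid, MeOH, 0 °C
Reagents that add atoms: none
Why: Proposed new method: the IDPi acid is turned by methallyl‑SiMe3 into a silylium–IDPi ion pair that first O‑silylates the three carbinols (self‑protection) and then activates the enal carbonyl inside the confined chiral anion, so that Chan's diene adds 1,2 through its terminal carbon on the Re face (5R, catalyst enantiomer fixed on a model enal) and silyl transfer to the aldolate turns the catalyst over before methanolic citric acid strips all SiMe3 groups; the closest known reaction type is the disulfonimide/IDPi‑catalysed (vinylogous) Mukaiyama aldol of silyl ketene acetals and enolsilanes with aldehydes (silylium counteranion‑directed catalysis), together with the SiCl4/bisphosphoramide vinylogous aldol of Chan's diene.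

Step 10
Reactants: 17 methyl (5R,6E,9R,10E,13R,14E,16S,17R,18E)-5,9,13,17-tetrahydroxy-19-iodo-16,18-dimethyl-3-oxononadeca-6,10,14,18-tetraenoate
Product: 19 (4R,6R)-4-hydroxy-6-[(1E,4R,5E,8R,9E,11S,12R,13E)-4,8,12-trihydroxy-14-iodo-11,13-dimethyltetradeca-1,5,9,13-tetraen-1-yl]oxan-2-one, via anti-diol ester 18 (not isolated)
Conditions: Me4NBH(OAc)3 (8 equiv), MeCN/AcOH 1:1, −30 °C; aq potassium sodium tartrate work-up; then PPTS (0.2 equiv), CH2Cl2, rt
Reagents that add atoms: none
Why: Evans–Saksena reduction delivers hydride intramolecularly from the C5–O‑bound acetoxyborohydride to give the 1,3‑anti diol (3R), and acid‑catalysed lactonisation of the C5 hydroxyl onto the ester closes the cis‑4,6‑disubstituted δ‑lactone.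

Step 11
Reactants: 20 but-1-ene; 21 bromoethene
Product: 23 (4S)-4-methylhex-1-ene, via alkylalane 22 (not isolated)
Conditions: Me3Al (1.5 equiv), (+)-bis(1-neomenthylindenyl)zirconium dichloride [(+)-(NMI)2ZrCl2] (3 mol %), (MeAlO)n (cat.), CH2Cl2, 0 °C; evaporate; Zn(OTf)2 (1 equiv), DMF; Pd(DPEphos)Cl2 (3 mol %), i-Bu2AlH (6 mol %), 21 (4 equiv), 70 °C; distilled
Reagents that add atoms: trimethylaluminium C[Al](C)C
Why: Zr‑catalysed asymmetric carboalumination (ZACA) sets C26 (S, about 75–80 % ee here) with the antipode of the catalyst that gives (R)-2-methylalkyl alanes, and Zn‑promoted, Pd‑catalysed Negishi‑type vinylation of the alane extends the chain.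

Step 12
Reactants: 23 (4S)-4-methylhex-1-ene; 21 bromoethene
Product: 25 (4R,6S)-4,6-dimethyloct-1-ene, via alkylalane 24 (not isolated)
Conditions: Me3Al (1.5 equiv), (+)-(NMI)2ZrCl2 (3 mol %), (MeAlO)n (cat.), CH2Cl2, 0 °C; evaporate; Zn(OTf)2 (1 equiv), DMF; Pd(DPEphos)Cl2 (3 mol %), i-Bu2AlH (6 mol %), 21 (4 equiv), 70 °C
Reagents that add atoms: trimethylaluminium C[Al](C)C
Why: A second ZACA with the same catalyst enantiomer sets C24 syn to C26 under catalyst control (the 4R label is only a CIP priority change), followed by the same Pd‑catalysed vinylation.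

Step 13
Reactants: 25 (4R,6S)-4,6-dimethyloct-1-ene
Product: 27 (2R,4S,6S)-2,4,6-trimethyloctan-1-ol, via alkylalane 26 (not isolated)
Conditions: Me3Al (1.5 equiv), (−)-(NMI)2ZrCl2 (3 mol %), (MeAlO)n (cat.), CH2Cl2, 0 °C; then O2, 0 °C to rt; aq HCl; chromatography to remove minor diastereomers
Reagents that add atoms: trimethylaluminium C[Al](C)C; dioxygen O=O
Why: A third ZACA with the antipodal catalyst sets C22 anti to C24, oxidation of the C–Al bond gives the alcohol, and removal of the minor diastereomers raises the enantiopurity of the major one by statistical amplification.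

Step 14
Reactants: 27 (2R,4S,6S)-2,4,6-trimethyloctan-1-ol
Product: 28 (2R,4S,6S)-2,4,6-trimethyloctanal
Conditions: TEMPO (10 mol %), PhI(OAc)2 (1.1 equiv), CH2Cl2, rt
Reagents that add atoms: none
Why: Oxoammonium (TEMPO) oxidation gives the α‑branched aldehyde under neutral conditions without epimerising C22.

Step 15
Reactants: 28 (2R,4S,6S)-2,4,6-trimethyloctanal
Product: 29 (3R,5S,7S)-1,1-dibromo-3,5,7-trimethylnon-1-ene
Conditions: CBr4 (2 equiv), PPh3 (4 equiv), 2,6-lutidine, CH2Cl2, 0 °C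
Reagents that add atoms: carbon tetrabromide BrC(Br)(Br)Br
Why: Corey–Fuchs (Ramirez) dibromo‑olefination, buffered so that the α‑stereocentre is not epimerised.

Step 16
Reactants: 29 (3R,5S,7S)-1,1-dibromo-3,5,7-trimethylnon-1-ene
Product: 31 (4R,6S,8S)-4,6,8-trimethyldec-2-yn-1-ol, via lithium acetylide 30 (not isolated)
Conditions: n-BuLi (2.2 equiv), THF, −78 °C; then (CH2O)n, −78 °C to rt
Reagents that add atoms: formaldehyde C=O
Why: Second stage of the Corey–Fuchs alkyne synthesis (Br/Li exchange, 1,2‑shift, deprotonation), with the lithium acetylide trapped by formaldehyde.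

Step 17
Reactants: 31 (4R,6S,8S)-4,6,8-trimethyldec-2-yn-1-ol
Product: 32 (2E,4R,6S,8S)-4,6,8-trimethyl-2-(tributylstannyl)dec-2-en-1-ol
Conditions: Bu3SnH (1.3 equiv), PdCl2(PPh3)2 (2 mol %), THF, 0 °C; minor regioisomer removed on Et3N-deactivated silica
Reagents that add atoms: tributyltin hydride CCCC[SnH](CCCC)CCCC
Why: Pd‑catalysed syn‑hydrostannation puts tin on the carbon next to CH2OH (away from the α‑branched substituent), and syn addition fixes CH2OH cis to C22, the geometry needed for the 20Z olefin.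

Step 18
Reactants: 19 (4R,6R)-4-hydroxy-6-[(1E,4R,5E,8R,9E,11S,12R,13E)-4,8,12-trihydroxy-14-iodo-11,13-dimethyltetradeca-1,5,9,13-tetraen-1-yl]oxan-2-one; 32 (2E,4R,6S,8S)-4,6,8-trimethyl-2-(tributylstannyl)dec-2-en-1-ol
Product: 33 (4R,6R)-4-hydroxy-6-[(1E,4R,5E,8R,9E,11S,12R,13E,15Z,17R,19S,21S)-4,8,12-trihydroxy-15-(hydroxymethyl)-11,13,17,19,21-pentamethyltricosa-1,5,9,13,15-pentaen-1-yl]oxan-2-one (target)
Conditions: Pd(PPh3)4 (10 mol %), copper thiophene-2-carboxylate (1.5 equiv), [Bu4N][Ph2PO2] (1.5 equiv), degassed DMF, 0 °C to rt, dark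
Reagents that add atoms: none
Why: Copper‑assisted Stille coupling under neutral conditions joins C19 to C20 with retention of both olefin geometries and tolerates the free hydroxyls and the β‑hydroxy lactone.

## Compound list

1 | prop-2-yn-1-ol | C#CCO | starting material
2 | dimethyl[(1E)-3-(dimethylalumanyloxy)-2-methylprop-1-en-1-yl]aluminium | C/C(CO[Al](C)C)=C\[Al](C)C | intermediate
3 | (2E)-3-iodo-2-methylprop-2-en-1-ol | C/C(CO)=C\I | intermediate
4 | (2E)-3-iodo-2-methylprop-2-enal | C/C(C=O)=C\I | intermediate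
5 | 2-[(2Z)-but-2-en-1-yl]-4,4,5,5-tetramethyl-1,3,2-dioxaborolane | C/C=C\CB1OC(C)(C)C(C)(C)O1 | starting material
6 | (1E,3R,4S)-1-iodo-2,4-dimethylhexa-1,5-dien-3-ol | I/C=C(\C)[C@H](O)[C@@H](C)C=C | intermediate
7 | (2E)-but-2-enal | C/C=C/C=O | starting material
8 | (2E,4S,5R,6E)-5-hydroxy-7-iodo-4,6-dimethylhepta-2,6-dienal | I/C=C(\C)[C@H](O)[C@@H](C)/C=C/C=O | intermediate
9 | 4,4,5,5-tetramethyl-2-(prop-2-en-1-yl)-1,3,2-dioxaborolane | C=CCB1OC(C)(C)C(C)(C)O1 | starting material
10 | (1E,3R,4S,5E,7R)-1-iodo-2,4-dimethyldeca-1,5,9-triene-3,7-diol | I/C=C(\C)[C@H](O)[C@@H](C)/C=C/[C@H](O)CC=C | intermediate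
11 | (2E,5R,6E,8S,9R,10E)-5,9-dihydroxy-11-iodo-8,10-dimethylundeca-2,6,10-trienal | I/C=C(\C)[C@H](O)[C@@H](C)/C=C/[C@H](O)C/C=C/C=O | intermediate
12 | (1E,3R,4S,5E,7R,9E,11R)-1-iodo-2,4-dimethyltetradeca-1,5,9,13-tetraene-3,7,11-triol | I/C=C(\C)[C@H](O)[C@@H](C)/C=C/[C@H](O)C/C=C/[C@H](O)CC=C | intermediate
13 | (2E,5R,6E,9R,10E,12S,13R,14E)-5,9,13-trihydroxy-15-iodo-12,14-dimethylpentadeca-2,6,10,14-tetraenal | I/C=C(\C)[C@H](O)[C@@H](C)/C=C/[C@H](O)C/C=C/[C@H](O)C/C=C/C=O | intermediate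
14 | 1-methoxy-1,3-bis(trimethylsilyloxy)buta-1,3-diene | COC(O[Si](C)(C)C)=CC(=C)O[Si](C)(C)C | starting material
15 | (2E,5R,6E,9R,10E,12S,13R,14E)-15-iodo-12,14-dimethyl-5,9,13-tris(trimethylsilyloxy)pentadeca-2,6,10,14-tetraenal | I/C=C(\C)[C@H](O[Si](C)(C)C)[C@@H](C)/C=C/[C@H](O[Si](C)(C)C)C/C=C/[C@H](O[Si](C)(C)C)C/C=C/C=O | intermediate
16 | methyl (5R,6E,9R,10E,13R,14E,16S,17R,18E)-19-iodo-16,18-dimethyl-3,5,9,13,17-pentakis(trimethylsilyloxy)nonadeca-2,6,10,14,18-pentaenoate | I/C=C(\C)[C@H](O[Si](C)(C)C)[C@@H](C)/C=C/[C@H](O[Si](C)(C)C)C/C=C/[C@H](O[Si](C)(C)C)C/C=C/[C@H](O[Si](C)(C)C)CC(O[Si](C)(C)C)=CC(=O)OC | intermediate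
17 | methyl (5R,6E,9R,10E,13R,14E,16S,17R,18E)-5,9,13,17-tetrahydroxy-19-iodo-16,18-dimethyl-3-oxononadeca-6,10,14,18-tetraenoate | I/C=C(\C)[C@H](O)[C@@H](C)/C=C/[C@H](O)C/C=C/[C@H](O)C/C=C/[C@H](O)CC(=O)CC(=O)OC | intermediate
18 | methyl (3R,5R,6E,9R,10E,13R,14E,16S,17R,18E)-3,5,9,13,17-pentahydroxy-19-iodo-16,18-dimethylnonadeca-6,10,14,18-tetraenoate | I/C=C(\C)[C@H](O)[C@@H](C)/C=C/[C@H](O)C/C=C/[C@H](O)C/C=C/[C@H](O)C[C@@H](O)CC(=O)OC | intermediate
19 | (4R,6R)-4-hydroxy-6-[(1E,4R,5E,8R,9E,11S,12R,13E)-4,8,12-trihydroxy-14-iodo-11,13-dimethyltetradeca-1,5,9,13-tetraen-1-yl]oxan-2-one | I/C=C(\C)[C@H](O)[C@@H](C)/C=C/[C@H](O)C/C=C/[C@H](O)C/C=C/[C@H]1C[C@@H](O)CC(=O)O1 | intermediate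
20 | but-1-ene | CCC=C | starting material
21 | bromoethene | C=CBr | starting material
22 | dimethyl[(2S)-2-methylbutyl]aluminium | CC[C@H](C)C[Al](C)C | intermediate
23 | (4S)-4-methylhex-1-ene | CC[C@H](C)CC=C | intermediate
24 | [(2S,4S)-2,4-dimethylhexyl]dimethylaluminium | CC[C@H](C)C[C@H](C)C[Al](C)C | intermediate
25 | (4R,6S)-4,6-dimethyloct-1-ene | CC[C@H](C)C[C@H](C)CC=C | intermediate
26 | dimethyl[(2R,4S,6S)-2,4,6-trimethyloctyl]aluminium | CC[C@H](C)C[C@H](C)C[C@@H](C)C[Al](C)C | intermediate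
27 | (2R,4S,6S)-2,4,6-trimethyloctan-1-ol | CC[C@H](C)C[C@H](C)C[C@@H](C)CO | intermediate
28 | (2R,4S,6S)-2,4,6-trimethyloctanal | CC[C@H](C)C[C@H](C)C[C@@H](C)C=O | intermediate
29 | (3R,5S,7S)-1,1-dibromo-3,5,7-trimethylnon-1-ene | CC[C@H](C)C[C@H](C)C[C@@H](C)C=C(Br)Br | intermediate
30 | [(3R,5S,7S)-3,5,7-trimethylnon-1-yn-1-yl]lithium | CC[C@H](C)C[C@H](C)C[C@@H](C)C#C[Li] | intermediate
31 | (4R,6S,8S)-4,6,8-trimethyldec-2-yn-1-ol | CC[C@H](C)C[C@H](C)C[C@@H](C)C#CCO | intermediate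
32 | (2E,4R,6S,8S)-4,6,8-trimethyl-2-(tributylstannyl)dec-2-en-1-ol | CC[C@H](C)C[C@H](C)C[C@@H](C)/C=C(/[Sn](CCCC)(CCCC)CCCC)CO | intermediate
33 | (4R,6R)-4-hydroxy-6-[(1E,4R,5E,8R,9E,11S,12R,13E,15Z,17R,19S,21S)-4,8,12-trihydroxy-15-(hydroxymethyl)-11,13,17,19,21-pentamethyltricosa-1,5,9,13,15-pentaen-1-yl]oxan-2-one | CC[C@H](C)C[C@H](C)C[C@@H](C)/C=C(/C=C(\C)[C@H](O)[C@@H](C)/C=C/[C@H](O)C/C=C/[C@H](O)C/C=C/[C@H]1C[C@@H](O)CC(=O)O1)CO | target

## Step count and risk

Total step count: 18 (each one‑pot sequence counted once). Longest linear sequence: 11 steps (steps 1–10, then step 18); the C20–C28 branch is 7 steps before the coupling.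

The three steps most likely to fail:

Step 9, the new silylium‑IDPi vinylogous aldol. The enantioselectivity with an enal of this kind is unknown. Competing 1,4‑addition, acetalisation of the enal by the silyl ethers, or ionisation of an allylic silyl ether could erode yield. The fallback uses known chemistry, sets out from 12 and comes back at 19. Crotonaldehyde 7 and Chan's diene 14 are combined under Lewis‑base catalysis (SiCl4, chiral bisphosphoramide, i‑Pr2NEt, CH2Cl2, −78 °C; Re‑face enantiomer of the catalyst) to give methyl (5R,6E)-5-hydroxy-3-oxooct-6-enoate F1. Me4NBH(OAc)3 in MeCN/AcOH at −30 °C then gives methyl (3R,5R,6E)-3,5-dihydroxyoct-6-enoate F2, and PPTS in CH2Cl2 closes (4R,6R)-4-hydroxy-6-[(1E)-prop-1-en-1-yl]oxan-2-one F3. Cross‑metathesis of the terminal olefin of 12 with F3 (3 equiv, second‑generation Hoveyda–Grubbs catalyst, CH2Cl2, 40 °C) then gives 19 directly, so steps 8–10 are bypassed and the aldol is run on a simple enal with no free hydroxyl.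

Step 8, the third cross‑metathesis. The substrate is a free triol with two internal allylic‑alcohol olefins and a vinyl iodide, so chain scission by secondary metathesis or Ru–H isomerisation is possible; steps 4 and 6 carry the same risk to a lesser degree. The fallback avoids metathesis, sets out from 11 and comes back at 13. An organocatalytic decarboxylative acetate aldol of 11 with 3-[(4-methoxyphenyl)sulfanyl]-3-oxopropanoic acid (cinchona‑squaramide catalyst, THF, 0 °C, Re‑face pseudo‑enantiomer) gives S-(4-methoxyphenyl) (3R,4E,7R,8E,10S,11R,12E)-3,7,11-trihydroxy-13-iodo-10,12-dimethyltrideca-4,8,12-trienethioate F4. i‑Bu2AlH in CH2Cl2 at −78 °C gives (3R,4E,7R,8E,10S,11R,12E)-3,7,11-trihydroxy-13-iodo-10,12-dimethyltrideca-4,8,12-trienal F5, which is used crude because it can eliminate water. Wittig olefination with Ph3P=CHCHO in toluene at rt then gives 13.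

Step 18, the Stille coupling. A hindered 1,1‑disubstituted alkenylstannane must couple with a trisubstituted iodide on an unprotected polyol lactone, so slow transmetalation, protodestannylation or cine substitution could intervene. The fallback changes the coupling manifold, sets out from 32 and comes back at 33. Iododestannylation of 32 (I2, CH2Cl2, 0 °C) gives (2E,4R,6S,8S)-2-iodo-4,6,8-trimethyldec-2-en-1-ol F6. Miyaura borylation (bis(pinacolato)diboron, PdCl2(dppf), KOAc, DMSO, 60 °C) gives (2Z,4R,6S,8S)-4,6,8-trimethyl-2-(4,4,5,5-tetramethyl-1,3,2-dioxaborolan-2-yl)dec-2-en-1-ol F7. Suzuki–Miyaura coupling of F7 with 19 (Pd(PPh3)4, K3PO4, THF/H2O, rt, then a PPTS wash to re‑close any opened lactone) gives 33.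

Further compounds

F1 | step 9 | methyl (5R,6E)-5-hydroxy-3-oxooct-6-enoate | C/C=C/[C@H](O)CC(=O)CC(=O)OC
F2 | step 9 | methyl (3R,5R,6E)-3,5-dihydroxyoct-6-enoate | C/C=C/[C@H](O)C[C@@H](O)CC(=O)OC
F3 | step 9 | (4R,6R)-4-hydroxy-6-[(1E)-prop-1-en-1-yl]oxan-2-one | C/C=C/[C@H]1C[C@@H](O)CC(=O)O1
F4 | step 8 | S-(4-methoxyphenyl) (3R,4E,7R,8E,10S,11R,12E)-3,7,11-trihydroxy-13-iodo-10,12-dimethyltrideca-4,8,12-trienethioate | I/C=C(\C)[C@H](O)[C@@H](C)/C=C/[C@H](O)C/C=C/[C@H](O)CC(=O)Sc1ccc(OC)cc1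
F5 | step 8 | (3R,4E,7R,8E,10S,11R,12E)-3,7,11-trihydroxy-13-iodo-10,12-dimethyltrideca-4,8,12-trienal | I/C=C(\C)[C@H](O)[C@@H](C)/C=C/[C@H](O)C/C=C/[C@H](O)CC=O
F6 | step 18 | (2E,4R,6S,8S)-2-iodo-4,6,8-trimethyldec-2-en-1-ol | CC[C@H](C)C[C@H](C)C[C@@H](C)/C=C(/I)CO
F7 | step 18 | (2Z,4R,6S,8S)-4,6,8-trimethyl-2-(4,4,5,5-tetramethyl-1,3,2-dioxaborolan-2-yl)dec-2-en-1-ol | CC[C@H](C)C[C@H](C)C[C@@H](C)/C=C(/B1OC(C)(C)C(C)(C)O1)CO
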